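**Plan**

1. Cuts: the CH2–C(=O) bond between the allylic CH2 of the Z side chain and the chain ketone (union of the two halves); the enone C=C (aldol condensation); two cyclobutane bonds of a [2+2] adduct that carries both quaternary carbons.
2. Enabling features: the chain ketone and the enone carbonyl are 1,5-related across the vicinal quaternary carbons C1/C2 of the cyclopentane, the pattern left by retro-aldol opening of a de Mayo cyclobutane. The Z-CH2–C(CH3)=CH–CH2 unit sits ortho to a phenol oxygen and can be tied back into a 2,5-dihydro-1-benzoxepine ring.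
3. Aryl half: methylhydroquinone, O-allylation, Claisen rearrangement, O-(2-methylallyl)ation, ring-closing metathesis give benzoxepine 6, whose ring fixes the Z alkene.
4. Acyl half: 2,2,6-trimethyl-1,3-dioxin-4-one and 1,2-dimethylcyclopentene give a cyclobutane photoadduct, resolved to 10.
5. Union: reductive opening of 6 to a Z-allylcerium, addition to the lactone C=O of 10, loss of acetone and strain-releasing retro-aldol give the 1,5-diketone with the new ketone stored as a silyl enol ether; aldol condensation at the free methyl ketone and global desilylation finish.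
6. Stereochemistry: cis quaternary carbons from the cis five-four ring fusion of the photoadduct, absolute configuration from its resolution; Z alkene from the seven-membered ring; E enone from elimination.

Key step: step 10

Assumption: the photocycloaddition is taken to give mainly the cis-anti-cis adduct; a minor cis-syn-cis isomer would be removed on silica before step 7.

**Route**

Step 1
Reactants: 1 2-methylbenzene-1,4-diol
Product: 2 2-methyl-4-(triisopropylsilyloxy)phenol
Conditions: i-Pr3SiCl (1.0 equiv), imidazole, DMF, 0 °C
Reagents that add atoms: chlorotriisopropylsilane, CC(C)[Si](Cl)(C(C)C)C(C)C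
Why: Selective phenol silylation: the hydroxyl next to the methyl group is shielded, so the bulky silyl chloride should react at the unhindered 4-OH.

Step 2
Reactants: 2 2-methyl-4-(triisopropylsilyloxy)phenol
Product: 3 triisopropyl[3-methyl-4-(prop-2-en-1-yloxy)phenoxy]silane
Conditions: allyl bromide, K2CO3, acetone, reflux
Reagents that add atoms: allyl bromide, C=CCBr
Why: Williamson ether synthesis: the remaining phenoxide is alkylated by the reactive allylic bromide under conditions that leave the aryl silyl ether intact.

Step 3
Reactants: 3 triisopropyl[3-methyl-4-(prop-2-en-1-yloxy)phenoxy]silane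
Product: 4 2-methyl-6-(prop-2-en-1-yl)-4-(triisopropylsilyloxy)phenol
Conditions: N,N-diethylaniline, 190 °C
Reagents that add atoms: none
Why: Aromatic Claisen rearrangement ([3,3]-sigmatropic shift): the only free ortho position is C6 (C2 carries the methyl group, the para position the silyloxy group), so the allyl group can end up only there.

Step 4
Reactants: 4 2-methyl-6-(prop-2-en-1-yl)-4-(triisopropylsilyloxy)phenol
Product: 5 triisopropyl[3-methyl-4-(2-methylprop-2-en-1-yloxy)-5-(prop-2-en-1-yl)phenoxy]silane
Conditions: 3-bromo-2-methylprop-1-ene, K2CO3, acetone, reflux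
Reagents that add atoms: 3-bromo-2-methylprop-1-ene, CC(=C)CBr
Why: Williamson ether synthesis on the regenerated phenol, which brings in the 2-methylallyl unit that will carry the alkene methyl group and the future nucleophilic CH2.

Step 5
Reactants: 5 triisopropyl[3-methyl-4-(2-methylprop-2-en-1-yloxy)-5-(prop-2-en-1-yl)phenoxy]silane
Product: 6 triisopropyl[(3,9-dimethyl-2,5-dihydro-1-benzoxepin-7-yl)oxy]silane
Conditions: second-generation Grubbs catalyst (3 mol %), CH2Cl2, 40 °C
Reagents that add atoms: none
Why: Ring-closing metathesis of the allyl and 2-methylallyl groups with loss of ethene; the seven-membered ring can hold the new trisubstituted alkene only with its two ring CH2 groups cis, which is the Z geometry of the target side chain.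

Step 6
Reactants: 7 2,2,6-trimethyl-4H-1,3-dioxin-4-one; 8 1,2-dimethylcyclopentene
Product: 9 racemic cis-anti-cis photoadduct (cyclobutane fused across C5–C6 of 2,2,6-trimethyl-1,3-dioxan-4-one and across C1–C2 of 1,2-dimethylcyclopentane; C5 bonded to C1; both cyclopentane methyl groups on the cyclobutane face that carries the lactone carbonyl carbon and the ring oxygen)
Conditions: hν (300 nm, Pyrex), 8 (5 equiv), MeCN, 0 °C
Reagents that add atoms: none
Why: [2+2] Enone–alkene photocycloaddition (first stage of a de Mayo reaction) of the excited dioxinone to the electron-rich alkene; a five-four ring fusion can only be cis, so the two methyl-bearing carbons become cis quaternary centers (racemic), the symmetric alkene leaves no regiochemical issue, and the two dioxanone ring-fusion centers are erased in step 10.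

Step 7
Reactants: 9 racemic cis-anti-cis photoadduct
Product: 10 single enantiomer of the photoadduct (cyclopentane carbons configured as C1/C2 of the target ring; see SMILES)
Conditions: preparative supercritical-fluid chromatography, amylose tris(3,5-dimethylphenylcarbamate) phase, CO2/MeOH
Reagents that add atoms: none
Why: Resolution: the four stereocenters of the rigid tricycle cannot epimerize, so chromatography on a chiral stationary phase should part the enantiomers and thereby fix the absolute configuration of both quaternary carbons, the configuration of the collected enantiomer being assigned by anomalous-dispersion X-ray analysis.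

Step 8
Reactants: 11 methyl 2-hydroxy-2-methylpropanoate
Product: 12 methyl 2-methyl-2-(triethylsilyloxy)propanoate
Conditions: Et3SiCl, imidazole, DMAP (cat.), DMF, rt
Reagents that add atoms: chlorotriethylsilane, CC[Si](Cl)(CC)CC
Why: Silyl protection of the tertiary alcohol so that the aldehyde made in step 9 has no free hydroxyl and the later enolate chemistry is not quenched.

Step 9
Reactants: 12 methyl 2-methyl-2-(triethylsilyloxy)propanoate
Product: 13 2-methyl-2-(triethylsilyloxy)propanal
Conditions: i-Bu2AlH, CH2Cl2, −78 °C; aq potassium sodium tartrate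
Reagents that add atoms: none
Why: Partial ester reduction: at −78 °C the α-alkoxy tetrahedral aluminate is stable, so the ester stops at the aldehyde, which has no α-hydrogen and cannot enolize.

Step 10
Reactants: 6 triisopropyl[(3,9-dimethyl-2,5-dihydro-1-benzoxepin-7-yl)oxy]silane; 10 single-enantiomer photoadduct
Product: 17 1-[(1R,2R)-1,2-dimethyl-2-{(4Z)-4-methyl-2-(triethylsilyloxy)-6-[3-methyl-2-(triethylsilyloxy)-5-(triisopropylsilyloxy)phenyl]hexa-1,4-dien-1-yl}cyclopentyl]ethan-1-one, via dilithio allyl phenoxide 14 (not isolated), via allylcerium dichloride 15 (not isolated), via ring-opened metal enolate 16 (not isolated)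
Conditions: lithium 4,4'-di-tert-butylbiphenylide (LiDBB, 2.0 equiv), THF, −78 °C; CeCl3 (anhydrous), −78 °C; 10, −78 °C; Et3SiCl, Et3N, −78 to 0 °C; aq NaHCO3
Reagents that add atoms: chlorotriethylsilane, CC[Si](Cl)(CC)CC
Why: Proposed new method: two-electron reduction of the allylic C2–O bond of 6 (reductive lithiation, the known route from allyl aryl ethers to allyllithiums) opens the benzoxepine to the phenoxide-tethered allyllithium 14 with the ring-enforced Z geometry, and CeCl3 turns it into the allylcerium 15, a reagent class known to hold its configuration at −78 °C and to attack carbonyl groups through the unsubstituted allyl terminus. Its CH2 terminus adds to the lactone carbonyl of 10 (acylation of an organometallic by a 1,3-dioxan-4-one); on warming the hemiketal alkoxide collapses, acetone leaves, and the resulting β-keto cyclobutanolate undergoes retro-aldol cleavage of the cyclobutane bond, driven by release of ring strain, which is the fragmentation half of a de Mayo reaction triggered by a carbon nucleophile instead of an alkoxide. No ring is closed (the benzoxepine, dioxanone and cyclobutane rings are opened) and no stereocenter is created: the two quaternary carbons come unchanged from 10 and the Z alkene from the seven-membered ring of 6. The step needs attack at the CH2 terminus (favoured by cerium and by the hindered lactone carbonyl), retention of the Z geometry (the Z allyl anion is also the favoured one, since the chain avoids the 2-methyl group and can chelate through the phenoxide) and single addition (the new ketone is born as its enolate 16 and never meets the allylmetal as a ketone). Silylation of 16 and of the phenoxide by Et3SiCl stores the new ketone as its regiodefined silyl enol ether, which keeps the two carbonyls of the 1,5-diketone apart for steps 11 and 12.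

Step 11
Reactants: 17 silyl enol ether methyl ketone (as named in step 10); 13 2-methyl-2-(triethylsilyloxy)propanal
Product: 18 1-[(1R,2R)-1,2-dimethyl-2-{dienyl side chain of 17}cyclopentyl]-3-hydroxy-4-methyl-4-(triethylsilyloxy)pentan-1-one (both C3 epimers)
Conditions: LiN(i-Pr)2, THF, −78 °C; 13; aq NH4Cl
Reagents that add atoms: none
Why: Directed (kinetic) aldol addition: LiN(i-Pr)2 can deprotonate the only ketone solely at its methyl group because the other α-carbon is quaternary and the second ketone is masked as a silyl enol ether, and the non-enolizable aldehyde 13 then accepts the enolate; the new carbinol center is not controlled and is removed in step 12.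

Step 12
Reactants: 18 aldol adduct
Product: 20 (2E)-1-[(1R,2R)-1,2-dimethyl-2-{dienyl side chain of 17}cyclopentyl]-4-methyl-4-(triethylsilyloxy)pent-2-en-1-one, via mesylate 19 (not isolated)
Conditions: MeSO2Cl, Et3N, CH2Cl2, 0 °C; then DBU, rt
Reagents that add atoms: none
Why: Mesylation followed by E1cB elimination completes the aldol condensation and should give the E enone, because the bulky silyloxy-bearing carbon and the acyl group avoid each other.

Step 13
Reactants: 20 fully silylated enone
Product: 21 (2E)-1-[(1R,2R)-2-{(4Z)-6-(2,5-dihydroxy-3-methylphenyl)-4-methyl-2-oxohex-4-en-1-yl}-1,2-dimethylcyclopentyl]-4-hydroxy-4-methylpent-2-en-1-one (CNP0212540.1)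
Conditions: Bu4NF, AcOH (1:1), THF, 0 °C to rt, argon
Reagents that add atoms: none
Why: Fluoride-mediated desilylation buffered by acetic acid frees both phenols and the tertiary alcohol and converts the silyl enol ether into the ketone by protonation at its α-carbon (the CH next to the ring), so the Z β,γ-double bond is not moved into conjugation.

**Compound list**

1 | 2-methylbenzene-1,4-diol | Cc1cc(O)ccc1O | starting material
2 | 2-methyl-4-(triisopropylsilyloxy)phenol | Cc1cc(O[Si](C(C)C)(C(C)C)C(C)C)ccc1O | intermediate
3 | triisopropyl[3-methyl-4-(prop-2-en-1-yloxy)phenoxy]silane | C=CCOc1ccc(O[Si](C(C)C)(C(C)C)C(C)C)cc1C | intermediate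
4 | 2-methyl-6-(prop-2-en-1-yl)-4-(triisopropylsilyloxy)phenol | C=CCc1cc(O[Si](C(C)C)(C(C)C)C(C)C)cc(C)c1O | intermediate
5 | triisopropyl[3-methyl-4-(2-methylprop-2-en-1-yloxy)-5-(prop-2-en-1-yl)phenoxy]silane | CC(=C)COc1c(C)cc(O[Si](C(C)C)(C(C)C)C(C)C)cc1CC=C | intermediate
6 | triisopropyl[(3,9-dimethyl-2,5-dihydro-1-benzoxepin-7-yl)oxy]silane | CC1=CCc2cc(O[Si](C(C)C)(C(C)C)C(C)C)cc(C)c2OC1 | intermediate
7 | 2,2,6-trimethyl-4H-1,3-dioxin-4-one | CC1=CC(=O)OC(C)(C)O1 | starting material
8 | 1,2-dimethylcyclopentene | CC1=C(C)CCC1 | starting material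
9 | racemic cis-anti-cis photoadduct of 7 and 8 (relative configuration shown) | C[C@@]12OC(C)(C)OC(=O)[C@@H]1[C@@]1(C)CCC[C@@]21C | intermediate
10 | photoadduct, single enantiomer (absolute configuration shown) | C[C@@]12OC(C)(C)OC(=O)[C@@H]1[C@@]1(C)CCC[C@@]21C | intermediate
11 | methyl 2-hydroxy-2-methylpropanoate | COC(=O)C(C)(C)O | starting material
12 | methyl 2-methyl-2-(triethylsilyloxy)propanoate | COC(=O)C(C)(C)O[Si](CC)(CC)CC | intermediate
13 | 2-methyl-2-(triethylsilyloxy)propanal | O=CC(C)(C)O[Si](CC)(CC)CC | intermediate
14 | lithium 2-[(2Z)-4-lithio-3-methylbut-2-en-1-yl]-6-methyl-4-(triisopropylsilyloxy)phenolate | C/C(=C/Cc1cc(O[Si](C(C)C)(C(C)C)C(C)C)cc(C)c1O[Li])C[Li] | intermediate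
15 | (2Z)-allylcerium dichloride derived from 14 (lithium phenoxide) | C/C(=C/Cc1cc(O[Si](C(C)C)(C(C)C)C(C)C)cc(C)c1O[Li])C[Ce](Cl)Cl | intermediate
16 | ring-opened metal enolate (drawn as the lithium salt; enolate geometry open) | C/C(=C/Cc1cc(O[Si](C(C)C)(C(C)C)C(C)C)cc(C)c1O[Li])CC(O[Li])=C[C@@]1(C)CCC[C@@]1(C)C(C)=O | intermediate
17 | 1-[(1R,2R)-1,2-dimethyl-2-{(4Z)-4-methyl-2-(triethylsilyloxy)-6-[3-methyl-2-(triethylsilyloxy)-5-(triisopropylsilyloxy)phenyl]hexa-1,4-dien-1-yl}cyclopentyl]ethan-1-one (enol ether geometry open) | C/C(=C/Cc1cc(O[Si](C(C)C)(C(C)C)C(C)C)cc(C)c1O[Si](CC)(CC)CC)CC(O[Si](CC)(CC)CC)=C[C@@]1(C)CCC[C@@]1(C)C(C)=O | intermediate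
18 | 3-hydroxy-4-methyl-4-(triethylsilyloxy)pentan-1-one bearing at C1 the (1R,2R)-cyclopentyl unit of 17 (C3 epimers) | C/C(=C/Cc1cc(O[Si](C(C)C)(C(C)C)C(C)C)cc(C)c1O[Si](CC)(CC)CC)CC(O[Si](CC)(CC)CC)=C[C@@]1(C)CCC[C@@]1(C)C(=O)CC(O)C(C)(C)O[Si](CC)(CC)CC | intermediate
19 | 3-methanesulfonate of 18 | C/C(=C/Cc1cc(O[Si](C(C)C)(C(C)C)C(C)C)cc(C)c1O[Si](CC)(CC)CC)CC(O[Si](CC)(CC)CC)=C[C@@]1(C)CCC[C@@]1(C)C(=O)CC(OS(C)(=O)=O)C(C)(C)O[Si](CC)(CC)CC | intermediate
20 | (2E)-4-methyl-4-(triethylsilyloxy)pent-2-en-1-one bearing at C1 the (1R,2R)-cyclopentyl unit of 17 | C/C(=C/Cc1cc(O[Si](C(C)C)(C(C)C)C(C)C)cc(C)c1O[Si](CC)(CC)CC)CC(O[Si](CC)(CC)CC)=C[C@@]1(C)CCC[C@@]1(C)C(=O)/C=C/C(C)(C)O[Si](CC)(CC)CC | intermediate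
21 | (2E)-1-[(1R,2R)-2-{(4Z)-6-(2,5-dihydroxy-3-methylphenyl)-4-methyl-2-oxohex-4-en-1-yl}-1,2-dimethylcyclopentyl]-4-hydroxy-4-methylpent-2-en-1-one | C/C(=C/Cc1cc(O)cc(C)c1O)CC(=O)C[C@@]1(C)CCC[C@@]1(C)C(=O)/C=C/C(C)(C)O | target

**Count**

Total steps: 13. Longest linear sequence: 9 (steps 1–5, then 10–13).

**Steps most likely to fail**

1. Step 10 (proposed new method). Possible failures: attack through the substituted allyl terminus; E/Z equilibration of the allylmetal; enolization of the lactone instead of addition; early collapse of the adduct so that released acetone consumes allylmetal; proton transfer from the methyl ketone to the enolate followed by aldol ring closure before silylation.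
Fallback (known chemistry; sets out from 10 and 6, comes back at 21): the fragmentation and the union are separated. Methanolysis of 10 (K2CO3, MeOH) triggers the classical de Mayo retro-aldol and gives methyl 2-[(1R,2R)-2-acetyl-1,2-dimethylcyclopentyl]acetate F1. Its methyl ketone is condensed with 13 before any second ketone exists: LiN(i-Pr)2 at −78 °C then 13 gives the aldol F2, MeSO2Cl/Et3N gives the mesylate F3, and DBU gives the enone ester F4. The ester is converted into the N-methoxy-N-methylamide F5 (MeNHOMe·HCl, i-PrMgCl, −20 °C). The allylcerium 15, made from 6 as in step 10, is acylated once by F5 through the stable chelated adduct to give the ketone F6 with a free ortho phenol. Bu4NF/AcOH then gives 21.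

2. Step 7. Possible failures: incomplete separation of the enantiomers, or of the minor ring-fusion isomer, on the chiral phase; low throughput.
Fallback (sets out from 7, comes back at 17): the ketal ketone becomes a chiral auxiliary. Heating 7 with (2S,5R)-menthone in xylene at 140 °C (acetylketene transfer, acetone distilled off) gives the menthone spiro dioxinone F7 (either spiro epimer serves). Irradiation with 8 gives photoadducts that are diastereomers and separable on silica. The cis-anti-cis menthone-ketal photoadduct F8 with the required cyclopentane configuration is used in step 10 in place of 10; the cascade then expels menthone, which is less electrophilic than acetone, and gives 17.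

3. Step 13. Possible failures: air oxidation of the liberated hydroquinone during desilylation and chromatography; incomplete cleavage of the hindered silyl ethers, which forces longer exposure.
Fallback (sets out from 20, comes back at 21): the oxidation is driven to completion instead of being fought. The crude desilylation product is shaken with Ag2O in Et2O to give the benzoquinone F9, which is purified at this stable oxidation level and then reduced with aqueous Na2S2O4 to 21.

Further compounds
F1 | step 10 | methyl 2-[(1R,2R)-2-acetyl-1,2-dimethylcyclopentyl]acetate | COC(=O)C[C@@]1(C)CCC[C@@]1(C)C(C)=O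
F2 | step 10 | methyl 2-{(1R,2R)-2-[3-hydroxy-4-methyl-4-(triethylsilyloxy)pentanoyl]-1,2-dimethylcyclopentyl}acetate (C3 epimers) | COC(=O)C[C@@]1(C)CCC[C@@]1(C)C(=O)CC(O)C(C)(C)O[Si](CC)(CC)CC
F3 | step 10 | 3-methanesulfonate of F2 | COC(=O)C[C@@]1(C)CCC[C@@]1(C)C(=O)CC(OS(C)(=O)=O)C(C)(C)O[Si](CC)(CC)CC
F4 | step 10 | methyl 2-{(1R,2R)-1,2-dimethyl-2-[(2E)-4-methyl-4-(triethylsilyloxy)pent-2-enoyl]cyclopentyl}acetate | COC(=O)C[C@@]1(C)CCC[C@@]1(C)C(=O)/C=C/C(C)(C)O[Si](CC)(CC)CC
F5 | step 10 | N-methoxy-N-methyl-2-{(1R,2R)-1,2-dimethyl-2-[(2E)-4-methyl-4-(triethylsilyloxy)pent-2-enoyl]cyclopentyl}acetamide | CON(C)C(=O)C[C@@]1(C)CCC[C@@]1(C)C(=O)/C=C/C(C)(C)O[Si](CC)(CC)CC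
F6 | step 10 | (2E)-1-[(1R,2R)-2-{(4Z)-6-[2-hydroxy-3-methyl-5-(triisopropylsilyloxy)phenyl]-4-methyl-2-oxohex-4-en-1-yl}-1,2-dimethylcyclopentyl]-4-methyl-4-(triethylsilyloxy)pent-2-en-1-one | C/C(=C/Cc1cc(O[Si](C(C)C)(C(C)C)C(C)C)cc(C)c1O)CC(=O)C[C@@]1(C)CCC[C@@]1(C)C(=O)/C=C/C(C)(C)O[Si](CC)(CC)CC
F7 | step 7 | spiro dioxinone from 7 and (2S,5R)-menthone (6-methyl-1,3-dioxin-4-one with C2 as the menthane spiro carbon; spiro configuration open) | CC1=CC(=O)OC2(O1)C[C@H](C)CC[C@H]2C(C)C
F8 | step 7 | cis-anti-cis photoadduct of F7 and 8, diastereomer with the cyclopentane configuration of 10 (spiro configuration open) | C[C@@]12OC3(C[C@H](C)CC[C@H]3C(C)C)OC(=O)[C@@H]1[C@@]1(C)CCC[C@@]21C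
F9 | step 13 | 2-{(2Z)-6-[(1R,2R)-2-((2E)-4-hydroxy-4-methylpent-2-enoyl)-1,2-dimethylcyclopentyl]-3-methyl-5-oxohex-2-en-1-yl}-6-methyl-1,4-benzoquinone | C/C(=C/CC1=CC(=O)C=C(C)C1=O)CC(=O)C[C@@]1(C)CCC[C@@]1(C)C(=O)/C=C/C(C)(C)O
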